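## Structural features

The target 30 has five rings. Pyrrolidine ring A and azepine ring B share the nitrogen and the ring-fusion CH; ring B carries, next to that CH, the spiro carbon of α-methyl-γ-lactone ring C, and is fused through its N–CH–O carbon and the adjacent sp2 carbon to α-methylbutenolide ring D; α-methyl-γ-lactone ring E hangs on the second α-carbon of ring A. There are seven stereocentres. The O–CH of ring E, the N–CH of ring A that bears it (threo pair), the ring-fusion CH across nitrogen (2,5-trans on ring A) and the quaternary spiro carbon stand in one row; the two CHMe centres sit 1,3 to the lactone carbinol carbons, and the aminal CH stands alone between N and O. The fragile groups are the N,O-acetal of ring D (opens and epimerises in acid or base), the two epimerisable CHMe centres, and the three lactones, which a free secondary amine can attack by O-to-N acyl transfer. The real difficulty is the fully substituted spiro carbon directly attached to the ring-fusion CH, a quaternary–tertiary pair that must be set with control before ring B exists. The key step uses the fact that this spiro carbon, shared by rings B and C, is a tertiary alkoxy carbon next to the nitrogen-bearing CH of ring A: it can be a ketone carbon that receives the CH2CH2 arm of ring B as a nucleophile, while the ring C oxygen closes on an ester carbonyl three bonds away.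

## Logic of the disconnections

30 ⇒ 28. The bond between the ring A nitrogen and the aminal carbon is cut and the nitrogen is capped as a tert-butyl carbamate. This is the most labile bond of 30 and lies at the aldehyde oxidation level, so it is made last; the cut removes ring B and the only epimerisable ring-junction centre from all earlier compounds. The forward step must free the amine and let it reach the masked aldehyde carbon (seven-membered closure) before it attacks a lactone, and the aminal configuration must be the one favoured at equilibrium.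

28 ⇒ 25. No skeletal bond is cut; the hydroxybutenolide is traced back to a furan with silicon on the α-carbon next to the methyl-bearing carbon. A furan survives the organometallic fragment union, which a butenolide would not, and the silicon decides which α-carbon becomes the lactone carbonyl. The forward photooxygenation must touch only the furan, and silicon must be correctly placed from the start.

25 ⇒ 13 + 23. The bond from the spiro carbon to the CH2 of the arm and the O–C(=O) bond of ring C are cut; 23 comes from 21 through 22. This is the most convergent cut, at the most hindered carbon, and leaves one fragment with five stereocentres and one with none. The forward step needs addition to the ketone of 13 only, on the Felkin–Anh face set by the neighbouring N-bearing CH, without enolisation, followed by closure of the alkoxide on the methyl ester.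

13 ⇒ 9 + 12. The bond between the ketone carbon and its CH2 is cut; 12 comes from 11 and 11 from 10. This places the CHMe centre of ring C in a chiral building block, so ring C needs no stereoselective reaction. The forward acylation must not epimerise the α-amino acyl carbon and must spare the ester of the nucleophile and the lactone, which calls for a thioester, an organozinc reagent and palladium catalysis.

9 ⇒ 8 ⇒ 7 ⇒ 5 + 2. After functional group changes at the carboxyl carbon and removal of two hydrogens from ring E, the bond between ring A and the O–CH of ring E is cut. One C–C bond formation sets both adjacent stereocentres and the third centre of ring E follows by hydrogenation. The forward addition must occur anti to the ester on the iminium ring (2,5-trans) and with threo topicity, and the hydrogenation from the face opposite ring A; the benzyl ester lets the same hydrogenation uncover the acid.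

5 ⇒ 3 and 2 ⇒ 1. These are functional group changes only: partial reduction of the imide-type carbonyl of 3 with exchange of OH for OMe, and enol silylation of 1. Both starting materials carry their full carbon skeleton, and 3 brings the ring-fusion stereocentre. The reduction must stop at the hemiaminal and spare the benzyl ester.

21 ⇒ 19 ⇒ 17 ⇒ 16 ⇒ 14. The C–CH3 bond, the C–Si bond and the bond from the furan to the CH2CH2 chain are cut in turn (with OH/Cl exchange between 17 and 16). The two bromines of 14 are regiochemical markers: one is exchanged for the chain; the other first acidifies the neighbouring α-CH, which takes silicon, and is then exchanged for methyl, so silicon ends next to methyl by construction. Each metalation must outrun any reaction of the chloroethyl group, which is why the chain halide is chloride.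

## Other disconnections considered

Alternative 1: The cut is at both C–N bonds of the ring-fusion nitrogen, N–C(ring fusion) and N–C(=O), after raising the aminal carbon to the lactam level. Forward, the azido ketone A1 (a 2-alkylidenecyclohexanone with ring C in place and a secondary azide on a three-carbon tether) is treated with a protic or Lewis acid; the azide adds to the ketone, the tether-bearing α-carbon migrates to nitrogen with loss of N2, and lactam A2 forms with rings A and B closed together.
- In favour: two rings and both C–N bonds arise in one step with retention at the migrating carbon; the quaternary carbon and its neighbour would be fixed on a six-membered carbocycle, where relative configuration is easier to control than in the open-chain ketone 13; no free secondary amine ever faces a lactone.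
- Against: the carbonyl of A1 is an enone carbonyl and a poorer electrophile; the electron-poor alkylidene can compete for the azide by cycloaddition; the acid must coexist with two lactones and an allyl ester; and A2 still needs reduction of one amide carbonyl to the aminal level in the presence of three ester-type carbonyls before ring D can close.
- Comparison: structurally A1 must be assembled linearly on one carbocycle, whereas 13 and 21 are made in parallel. Mechanistically the rearrangement is at least the equal of step 12 in bond-forming power and is the better plan on amine–lactone compatibility. In step economy it should be longer, because of the assembly of A1 and the oxidation-level correction after A2, against only steps 13 and 14 here.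

Alternative 2: The cut is the CH2–CH2 bridge of ring B, taken back to a C=C bond. Forward, the divinyl aminal A3 (vinyl on the spiro carbon, vinyl on the butenolide β-carbon, N,O-acetal already formed) is closed with the second-generation Grubbs catalyst to diene A4, and the new disubstituted alkene is then hydrogenated selectively.
- In favour: the nucleophile that builds the spiro carbon would be a vinyl-metal reagent from the shelf instead of the four-step arm 21; no photooxygenation is needed; ring-closing metathesis to seven-membered nitrogen heterocycles is well established.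
- Against: the N,O-acetal of A3 must be formed intermolecularly from a hindered 2,5-disubstituted pyrrolidine and then survive metathesis; the amine can bind ruthenium; both alkenes are poor partners (one on a fully substituted carbon, one part of an electron-poor diene); A4 is a dienyl aminal that can open or eliminate; the last hydrogenation must distinguish the ring alkene from the butenolide alkene and from allylic C–N and C–O bonds.
- Comparison: on structure the spiro carbon would come from the same kind of Felkin–Anh addition to a ketone like 13, so the plans are equal there, and the smaller nucleophile may make the addition easier. On mechanism, closing ring B on a preformed labile aminal is the weaker order than forming the aminal last. On step economy, fragment synthesis is shorter (a point for the alternative) but three operations follow the union against two here, so the totals should be similar with more fragile intermediates.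

Alternative 3: The cut is the N–C bond of ring A at the carbon bearing ring E, together with the O–CH bond of ring E. Forward, the secondary benzylamine A5, with a (Z)-alkene and a methyl ester in the chain, is treated with I2: 5-exo attack of nitrogen on the iodine-activated alkene closes ring A, nitrogen then displaces iodide, and the ester oxygen opens the three-membered ammonium ring at the exocyclic carbon to close ring E in A6.
- In favour: ring A, ring E and two stereocentres come from one step; the threo relation follows stereospecifically from anti addition and two inversions on a (Z)-alkene; the CHMe of ring E comes from a building block; the masked hydroxybutenolide of A5 and A6 (acetal plus tert-butyl ester on a (Z)-alkene) has its regiochemistry fixed by construction and needs no photooxygenation.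
- Against: the 2,5-trans relation depends on the alkene face attacked in an open-chain amine, which is less biased than the ring iminium ion 6; A5 is a free secondary amine next to lactone ring C and can undergo O-to-N acyl transfer; its N–CH centre next to the quaternary carbon must be made without the chiral pool; the benzyl group must later be removed from A6.
- Comparison: on structure the last closure of ring B is the same as step 14, so the plans are equal there; the alternative is better on the threo pair and on the masked butenolide, the chosen plan better on the quaternary–tertiary pair, which it takes from 3 and a Felkin–Anh addition. On mechanism it is a stereospecific cascade against two diastereoselective steps (3 and 4). On step economy A5 is a long linear chain with a (Z)-alkene and stereocentres set one after another, so the sequence should be longer and less convergent than 14 steps with a longest line of 8.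

Key step: step 12

## Remarks on the chemistry

- Assumption: the aminal carbon of 30 can epimerise by reversible opening of the N,O-acetal, so the configuration shown is taken to be the thermodynamically preferred one and is set under equilibrating conditions in step 14.
- Configuration check: Felkin–Anh addition anti to nitrogen gives (S) at the spiro carbon, as 30 requires. The (R) ester α-carbon of 13 comes unchanged from 10; iodide 11 is (S) only through a change of CIP priorities.
- Design choices that differ from the most obvious form of such a plan: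
  - An N-Boc prolyl chloride is not a usable acyl donor (it collapses to the N-carboxyanhydride and is prone to epimerisation), so the ketone is made from thioester 9.
  - A 3,4-dialkylfuran offers no handle for placing silicon next to the methyl group, so the arm is built from 14 with bromine as the regiochemical marker.
  - The chain halide is chloride so that it survives the lithiations.
  - The ester on the pyrrolidine is benzyl so that step 4 also frees the acid.
- Compound 3 is a catalogue compound (otherwise two routine steps from L-pyroglutamic acid).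

## Route

Step 1
Reactants: 1 3-methylfuran-2(5H)-one
Product: 2 3-methyl-2-[(triisopropylsilyl)oxy]furan
Conditions: i-Pr3SiOTf, Et3N, CH2Cl2, 0 °C
Reagents that add atoms: triisopropylsilyl trifluoromethanesulfonate, CC(C)[Si](C(C)C)(C(C)C)OS(=O)(=O)C(F)(F)F
Why: Soft enolisation of the butenolide by the amine in the presence of the silyl triflate gives the aromatic 2-silyloxyfuran by O-silylation (silyl dienol ether formation).

Step 2
Reactants: 3 2-benzyl 1-tert-butyl (2S)-5-oxopyrrolidine-1,2-dicarboxylate
Product: 5 2-benzyl 1-tert-butyl (2S)-5-methoxypyrrolidine-1,2-dicarboxylate, via hemiaminal 4 (not isolated)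
Conditions: LiBHEt3, THF, −78 °C; then MeOH, pyridinium p-toluenesulfonate (cat.), rt
Reagents that add atoms: methanol, CO
Why: LiBHEt3 reduces the imide-type ring carbonyl, activated by the N-Boc group, to the hemiaminal at −78 °C without touching the benzyl ester, and acid-catalysed exchange with methanol gives the stable N,O-acetal. The C-2 centre is not involved.

Step 3
Reactants: 5 2-benzyl 1-tert-butyl (2S)-5-methoxypyrrolidine-1,2-dicarboxylate; 2 3-methyl-2-[(triisopropylsilyl)oxy]furan
Product: 7 2-benzyl 1-tert-butyl (2S,5S)-5-[(2S)-4-methyl-5-oxo-2,5-dihydrofuran-2-yl]pyrrolidine-1,2-dicarboxylate, via N-acyliminium ion 6 (not isolated)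
Conditions: i-Pr3SiOTf (10 mol %), CH2Cl2, −78 to 0 °C
Reagents that add atoms: none
Why: Vinylogous Mukaiyama–Mannich reaction: the silyl triflate ionises the N,O-acetal and the γ-carbon of the silyloxyfuran adds to the N-acyliminium ion. The C-2 ester sits pseudoaxial to avoid A(1,3) strain with the carbamate and shields its own face, so attack anti to it should give the 2,5-trans ring, and the compact synclinal approach usual for silyloxyfurans and five-membered N-acyliminium ions should give the threo pair, (S) at the butenolide carbon.

Step 4
Reactants: 7 2-benzyl 1-tert-butyl (2S,5S)-5-[(2S)-4-methyl-5-oxo-2,5-dihydrofuran-2-yl]pyrrolidine-1,2-dicarboxylate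
Product: 8 (2S,5S)-1-(tert-butoxycarbonyl)-5-[(2S,4S)-4-methyl-5-oxooxolan-2-yl]pyrrolidine-2-carboxylic acid
Conditions: H2 (3 atm), Pd/C, EtOAc, rt
Reagents that add atoms: none
Why: Heterogeneous hydrogenation saturates the butenolide from the face opposite the pyrrolidinyl group, which places the methyl group cis to it ((S) at the new CHMe), and the same catalyst hydrogenolyses the benzyl ester to the acid.

Step 5
Reactants: 8 (2S,5S)-1-(tert-butoxycarbonyl)-5-[(2S,4S)-4-methyl-5-oxooxolan-2-yl]pyrrolidine-2-carboxylic acid
Product: 9 tert-butyl (2S,5S)-2-[(ethylsulfanyl)carbonyl]-5-[(2S,4S)-4-methyl-5-oxooxolan-2-yl]pyrrolidine-1-carboxylate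
Conditions: EtSH, EDC·HCl, DMAP (cat.), CH2Cl2, 0 °C to rt
Reagents that add atoms: ethanethiol, CCS
Why: Carbodiimide thioesterification (Steglich type); a urethane-protected proline-type acid cannot form an oxazolone, so the α-centre should keep its configuration.

Step 6
Reactants: 10 methyl (R)-3-hydroxy-2-methylpropanoate
Product: 11 methyl (S)-3-iodo-2-methylpropanoate
Conditions: I2, PPh3, imidazole, CH2Cl2, 0 °C to rt
Reagents that add atoms: iodine, II
Why: Appel-type iodination through the alkoxyphosphonium salt with SN2 displacement at the primary carbon; the stereocentre is not touched and its descriptor changes only through CIP priorities.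

Step 7
Reactants: 9 tert-butyl (2S,5S)-2-[(ethylsulfanyl)carbonyl]-5-[(2S,4S)-4-methyl-5-oxooxolan-2-yl]pyrrolidine-1-carboxylate; 11 methyl (S)-3-iodo-2-methylpropanoate
Product: 13 tert-butyl (2S,5S)-2-[(3R)-4-methoxy-3-methyl-4-oxobutanoyl]-5-[(2S,4S)-4-methyl-5-oxooxolan-2-yl]pyrrolidine-1-carboxylate, via zinc reagent 12 (not isolated)
Conditions: 11, Zn dust (activated with BrCH2CH2Br and Me3SiCl), THF, 40 °C; then 9, PdCl2(PPh3)2 (10 mol %), toluene, rt; NH4Cl (aq)
Reagents that add atoms: none
Why: Zinc inserts into the C–I bond to give the β-zinc ester (a zinc homoenolate), which does not add to esters or lactones; Fukuyama coupling (oxidative addition of the thioester C–S bond to zerovalent palladium, transmetalation, reductive elimination) gives the ketone. α-Amino thioesters couple under these neutral conditions without loss of configuration, and the CHMe centre of 12 is not the metalated carbon.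

Step 8
Reactants: 14 3,4-dibromofuran
Product: 16 2-(4-bromofuran-3-yl)ethan-1-ol, via 3-bromo-4-lithiofuran 15 (not isolated)
Conditions: n-BuLi (1.0 equiv), Et2O, −78 °C; then oxirane, BF3·OEt2, −78 °C
Reagents that add atoms: oxirane, C1CO1
Why: Bromine–lithium exchange of one of the two equivalent bromines gives 15, which opens BF3-activated oxirane at carbon; the low temperature prevents ring opening of the 3-lithiofuran.

Step 9
Reactants: 16 2-(4-bromofuran-3-yl)ethan-1-ol
Product: 17 3-bromo-4-(2-chloroethyl)furan
Conditions: PPh3, N-chlorosuccinimide (premixed), THF, 0 °C to rt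
Reagents that add atoms: N-chlorosuccinimide, O=C1CCC(=O)N1Cl
Why: Appel-type chlorination through the alkoxyphosphonium salt with SN2 displacement at the primary carbon; premixing phosphine and chlorinating agent keeps electrophilic chlorine away from the furan.

Step 10
Reactants: 17 3-bromo-4-(2-chloroethyl)furan
Product: 19 [3-bromo-4-(2-chloroethyl)furan-2-yl]trimethylsilane, via 2-lithiofuran 18 (not isolated)
Conditions: LiN(i-Pr)2, Me3SiCl (present from the start), THF, −78 °C
Reagents that add atoms: chlorotrimethylsilane, C[Si](C)(C)Cl
Why: Directed deprotonation: the furan α-CH next to bromine is the most acidic position (the known behaviour of 3-bromofuran), and 18 is trapped at once by the silyl chloride in the flask, so silicon is placed regiospecifically before halogen migration or attack on the alkyl chloride can occur.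

Step 11
Reactants: 19 [3-bromo-4-(2-chloroethyl)furan-2-yl]trimethylsilane
Product: 21 [4-(2-chloroethyl)-3-methylfuran-2-yl]trimethylsilane, via 3-lithiofuran 20 (not isolated)
Conditions: t-BuLi (2 equiv), Et2O, −78 °C; then MeI, −78 to −30 °C
Reagents that add atoms: iodomethane, CI
Why: Bromine–lithium exchange with t-BuLi is far faster at −78 °C than any reaction of a primary alkyl chloride, and the 3-furyllithium 20 is methylated by MeI. Silicon now stands next to methyl, as the later oxidation requires.

Step 12
Reactants: 21 [4-(2-chloroethyl)-3-methylfuran-2-yl]trimethylsilane; 13 tert-butyl (2S,5S)-2-[(3R)-4-methoxy-3-methyl-4-oxobutanoyl]-5-[(2S,4S)-4-methyl-5-oxooxolan-2-yl]pyrrolidine-1-carboxylate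
Product: 25 tert-butyl (2S,5S)-2-[(2S,4R)-4-methyl-2-{2-[4-methyl-5-(trimethylsilyl)furan-3-yl]ethyl}-5-oxooxolan-2-yl]-5-[(2S,4S)-4-methyl-5-oxooxolan-2-yl]pyrrolidine-1-carboxylate, via Grignard reagent 22 (not isolated), via organocerium reagent 23 (not isolated), via cerium alkoxide 24 (not isolated)
Conditions: 21, Mg, THF, 60 °C; CeCl3, THF, −78 °C; then 13, −78 to 0 °C; NH4Cl (aq)
Reagents that add atoms: none
Why: Grignard reagent 22 is transmetalated with CeCl3 to the weakly basic, strongly carbonyl-selective organocerium 23, which adds 1,2 to the ketone of 13 at −78 °C; the tertiary alkoxide 24 then attacks the methyl ester on warming and expels methoxide, so the C–C bond and lactone ring C form in one operation. The closest known reaction types are organocerium addition to γ-keto esters with spontaneous γ-lactonisation and Felkin–Anh-controlled addition to carbamate-protected α-amino ketones. Ring C closes by 5-exo-trig acyl substitution. The new quaternary stereocentre is controlled by the adjacent pyrrolidine C-2 of 13: in the Felkin–Anh transition state the N-Boc nitrogen stands perpendicular to the carbonyl and anti to the incoming CH2, the nucleophile passes the small hydrogen, and this delivers the (S) carbinol required for 25. A chelated transition state, which would give the epimer, is disfavoured because the carbamate nitrogen is a poor donor and the reagent is used in THF. The step needs selectivity for the ketone over ester, lactone and carbamate and no enolisation of the epimerisable α-centres; the higher electrophilicity of the ketone, the low temperature and the low basicity of the cerium reagent secure this. The CHMe of ring C is imported unchanged from 10, so only one stereocentre is created.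

Step 13
Reactants: 25 tert-butyl (2S,5S)-2-[(2S,4R)-4-methyl-2-{2-[4-methyl-5-(trimethylsilyl)furan-3-yl]ethyl}-5-oxooxolan-2-yl]-5-[(2S,4S)-4-methyl-5-oxooxolan-2-yl]pyrrolidine-1-carboxylate
Product: 28 tert-butyl (2S,5S)-2-{(2S,4R)-2-[2-(2-hydroxy-4-methyl-5-oxo-2,5-dihydrofuran-3-yl)ethyl]-4-methyl-5-oxooxolan-2-yl}-5-[(2S,4S)-4-methyl-5-oxooxolan-2-yl]pyrrolidine-1-carboxylate, via endoperoxide 26 (not isolated), via silyl ester 27 (not isolated)
Conditions: O2, hν, tetraphenylporphyrin (cat.), CH2Cl2, −78 °C; then H2O, rt
Reagents that add atoms: dioxygen, O=O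
Why: Singlet oxygen adds (4+2) across the furan to give 26; silicon migrates from carbon to the peroxide oxygen with O–O cleavage to give silyl ester 27 of the (Z)-4-oxo-enoic acid, and hydrolysis closes the γ-hydroxybutenolide. The carbon that bore silicon becomes the lactone carbonyl, so the carbonyl ends next to the methyl-bearing carbon; the hemiacetal carbon forms as a mixture, which is of no consequence.

Step 14
Reactants: 28 tert-butyl (2S,5S)-2-{(2S,4R)-2-[2-(2-hydroxy-4-methyl-5-oxo-2,5-dihydrofuran-3-yl)ethyl]-4-methyl-5-oxooxolan-2-yl}-5-[(2S,4S)-4-methyl-5-oxooxolan-2-yl]pyrrolidine-1-carboxylate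
Product: 30 target CNP0155196.1, via pyrrolidinium trifluoroacetate 29 (not isolated)
Conditions: CF3CO2H, CH2Cl2, 0 °C; evaporate; then NaHCO3 (aq), CH2Cl2, rt
Reagents that add atoms: none
Why: Acidolysis removes Boc; on neutralisation the secondary amine condenses with the hydroxybutenolide (a masked (Z)-4-oxo-enoic acid) through its open aldehyde form and the carboxylate recloses on the iminium carbon, the known conversion of γ-hydroxybutenolides into γ-aminobutenolides, here closing seven-membered ring B. The aminal centre forms reversibly and should settle in the more stable configuration, taken to be (S) as in 30.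

## Compound list

1 | 3-methylfuran-2(5H)-one | CC1=CCOC1=O | starting material
2 | 3-methyl-2-[(triisopropylsilyl)oxy]furan | Cc1ccoc1O[Si](C(C)C)(C(C)C)C(C)C | intermediate
3 | 2-benzyl 1-tert-butyl (2S)-5-oxopyrrolidine-1,2-dicarboxylate | O=C(OCc1ccccc1)[C@@H]1CCC(=O)N1C(=O)OC(C)(C)C | starting material
4 | 2-benzyl 1-tert-butyl (2S)-5-hydroxypyrrolidine-1,2-dicarboxylate (hemiaminal, both C-5 epimers) | O=C(OCc1ccccc1)[C@@H]1CCC(O)N1C(=O)OC(C)(C)C | intermediate
5 | 2-benzyl 1-tert-butyl (2S)-5-methoxypyrrolidine-1,2-dicarboxylate (both C-5 epimers) | O=C(OCc1ccccc1)[C@@H]1CCC(OC)N1C(=O)OC(C)(C)C | intermediate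
6 | (2S)-2-[(benzyloxy)carbonyl]-1-(tert-butoxycarbonyl)-3,4-dihydro-2H-pyrrol-1-ium (N-acyliminium ion) | O=C(OCc1ccccc1)[C@@H]1CCC=[N+]1C(=O)OC(C)(C)C | intermediate
7 | 2-benzyl 1-tert-butyl (2S,5S)-5-[(2S)-4-methyl-5-oxo-2,5-dihydrofuran-2-yl]pyrrolidine-1,2-dicarboxylate | O=C(OCc1ccccc1)[C@@H]1CC[C@@H]([C@@H]2C=C(C)C(=O)O2)N1C(=O)OC(C)(C)C | intermediate
8 | (2S,5S)-1-(tert-butoxycarbonyl)-5-[(2S,4S)-4-methyl-5-oxooxolan-2-yl]pyrrolidine-2-carboxylic acid | OC(=O)[C@@H]1CC[C@@H]([C@@H]2C[C@H](C)C(=O)O2)N1C(=O)OC(C)(C)C | intermediate
9 | tert-butyl (2S,5S)-2-[(ethylsulfanyl)carbonyl]-5-[(2S,4S)-4-methyl-5-oxooxolan-2-yl]pyrrolidine-1-carboxylate | CCSC(=O)[C@@H]1CC[C@@H]([C@@H]2C[C@H](C)C(=O)O2)N1C(=O)OC(C)(C)C | intermediate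
10 | methyl (R)-3-hydroxy-2-methylpropanoate | COC(=O)[C@H](C)CO | starting material
11 | methyl (S)-3-iodo-2-methylpropanoate | COC(=O)[C@H](C)CI | intermediate
12 | [(2S)-3-methoxy-2-methyl-3-oxopropyl]zinc iodide | COC(=O)[C@H](C)C[Zn]I | intermediate
13 | tert-butyl (2S,5S)-2-[(3R)-4-methoxy-3-methyl-4-oxobutanoyl]-5-[(2S,4S)-4-methyl-5-oxooxolan-2-yl]pyrrolidine-1-carboxylate | COC(=O)[C@H](C)CC(=O)[C@@H]1CC[C@@H]([C@@H]2C[C@H](C)C(=O)O2)N1C(=O)OC(C)(C)C | intermediate
14 | 3,4-dibromofuran | Brc1cocc1Br | starting material
15 | 3-bromo-4-lithiofuran | [Li]c1cocc1Br | intermediate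
16 | 2-(4-bromofuran-3-yl)ethan-1-ol | OCCc1cocc1Br | intermediate
17 | 3-bromo-4-(2-chloroethyl)furan | ClCCc1cocc1Br | intermediate
18 | [3-bromo-4-(2-chloroethyl)furan-2-yl]lithium | [Li]c1occ(CCCl)c1Br | intermediate
19 | [3-bromo-4-(2-chloroethyl)furan-2-yl]trimethylsilane | ClCCc1coc([Si](C)(C)C)c1Br | intermediate
20 | [4-(2-chloroethyl)-2-(trimethylsilyl)furan-3-yl]lithium | [Li]c1c(CCCl)coc1[Si](C)(C)C | intermediate
21 | [4-(2-chloroethyl)-3-methylfuran-2-yl]trimethylsilane | ClCCc1coc([Si](C)(C)C)c1C | intermediate
22 | {2-[4-methyl-5-(trimethylsilyl)furan-3-yl]ethyl}magnesium chloride | Cl[Mg]CCc1coc([Si](C)(C)C)c1C | intermediate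
23 | dichloro{2-[4-methyl-5-(trimethylsilyl)furan-3-yl]ethyl}cerium | Cl[Ce](Cl)CCc1coc([Si](C)(C)C)c1C | intermediate
24 | dichlorocerium alkoxide of methyl (2R,4S)-4-{(2S,5S)-1-(tert-butoxycarbonyl)-5-[(2S,4S)-4-methyl-5-oxooxolan-2-yl]pyrrolidin-2-yl}-4-hydroxy-2-methyl-6-[4-methyl-5-(trimethylsilyl)furan-3-yl]hexanoate | COC(=O)[C@H](C)C[C@@](O[Ce](Cl)Cl)(CCc1coc([Si](C)(C)C)c1C)[C@@H]1CC[C@@H]([C@@H]2C[C@H](C)C(=O)O2)N1C(=O)OC(C)(C)C | intermediate
25 | tert-butyl (2S,5S)-2-[(2S,4R)-4-methyl-2-{2-[4-methyl-5-(trimethylsilyl)furan-3-yl]ethyl}-5-oxooxolan-2-yl]-5-[(2S,4S)-4-methyl-5-oxooxolan-2-yl]pyrrolidine-1-carboxylate | Cc1c(CC[C@]2(C[C@@H](C)C(=O)O2)[C@@H]2CC[C@@H]([C@@H]3C[C@H](C)C(=O)O3)N2C(=O)OC(C)(C)C)coc1[Si](C)(C)C | intermediate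
26 | 2,5-endoperoxide of 25 (1-trimethylsilyl-2,3,7-trioxabicyclo[2.2.1]hept-5-ene core) | CC1=C(CC[C@]2(C[C@@H](C)C(=O)O2)[C@@H]2CC[C@@H]([C@@H]3C[C@H](C)C(=O)O3)N2C(=O)OC(C)(C)C)C2OOC1([Si](C)(C)C)O2 | intermediate
27 | trimethylsilyl (2Z)-3-formyl-2-methylpent-2-enoate carrying at C-5 the lactone C–pyrrolidine–lactone E unit of 25 | C[Si](C)(C)OC(=O)/C(C)=C(C=O)/CC[C@]1(C[C@@H](C)C(=O)O1)[C@@H]1CC[C@@H]([C@@H]2C[C@H](C)C(=O)O2)N1C(=O)OC(C)(C)C | intermediate
28 | tert-butyl (2S,5S)-2-{(2S,4R)-2-[2-(2-hydroxy-4-methyl-5-oxo-2,5-dihydrofuran-3-yl)ethyl]-4-methyl-5-oxooxolan-2-yl}-5-[(2S,4S)-4-methyl-5-oxooxolan-2-yl]pyrrolidine-1-carboxylate (both hemiacetal epimers) | CC1=C(CC[C@]2(C[C@@H](C)C(=O)O2)[C@@H]2CC[C@@H]([C@@H]3C[C@H](C)C(=O)O3)N2C(=O)OC(C)(C)C)C(O)OC1=O | intermediate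
29 | (2S,5S)-2-{(2S,4R)-2-[2-(2-hydroxy-4-methyl-5-oxo-2,5-dihydrofuran-3-yl)ethyl]-4-methyl-5-oxooxolan-2-yl}-5-[(2S,4S)-4-methyl-5-oxooxolan-2-yl]pyrrolidin-1-ium trifluoroacetate | CC1=C(CC[C@]2(C[C@@H](C)C(=O)O2)[C@@H]2CC[C@@H]([C@@H]3C[C@H](C)C(=O)O3)[NH2+]2)C(O)OC1=O.[O-]C(=O)C(F)(F)F | intermediate
30 | CNP0155196.1: pyrrolo[1,2-a]azepine fused at its N–CH–O carbon and the next ring carbon to a 3-methylbutenolide, with spiro α-methyl-γ-lactone ring C and appended α-methyl-γ-lactone ring E; aminal CH (S), spiro C (S), ring C CHMe (R), ring-fusion CH (S), ring A CH bearing ring E (S), ring E O–CH (S), ring E CHMe (S) | CC1=C2CC[C@]3(C[C@@H](C)C(=O)O3)[C@@H]3CC[C@@H]([C@@H]4C[C@H](C)C(=O)O4)N3[C@H]2OC1=O | target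

## Step count and risk

Total: 14 steps. Longest linear sequence: 8 steps from 3 (steps 2, 3, 4, 5, 7, 12, 13, 14). The arm 21 takes 4 steps from 14 and joins at step 12; 2 and 11 take one step each.

**Step 12 (key step).** The most likely failures are erosion of facial selectivity through a competing chelated transition state that involves the carbamate carbonyl, enolisation of the α-amino ketone by the organometallic, and attack of the tertiary alkoxide on the Boc carbonyl (cyclic carbamate formation) in competition with lactonisation.

Fallback: the two substituents of the carbinol carbon are introduced in the opposite order, which is stereochemically complementary, so an intrinsic preference for the chelated mode would then give the required configuration. It sets out from 9, 22 and 11 and returns at 25. Reagent 22 is transmetalated with ZnCl2 to {2-[4-methyl-5-(trimethylsilyl)furan-3-yl]ethyl}zinc chloride F1 and coupled with 9 under PdCl2(PPh3)2 catalysis to give tert-butyl (2S,5S)-2-{3-[4-methyl-5-(trimethylsilyl)furan-3-yl]propanoyl}-5-[(2S,4S)-4-methyl-5-oxooxolan-2-yl]pyrrolidine-1-carboxylate F2. Separately, 11 is reduced with i-Bu2AlH to (2S)-3-iodo-2-methylpropan-1-ol F3 and silylated (t-BuMe2SiCl, imidazole) to tert-butyl{[(2S)-3-iodo-2-methylpropyl]oxy}dimethylsilane F4. Iodine–lithium exchange of F4 (t-BuLi, Et2O, −78 °C), transmetalation with CeCl3 and addition to F2 should give tert-butyl (2S,5S)-2-{(3S,5R)-6-[(tert-butyldimethylsilyl)oxy]-3-hydroxy-5-methyl-1-[4-methyl-5-(trimethylsilyl)furan-3-yl]hexan-3-yl}-5-[(2S,4S)-4-methyl-5-oxooxolan-2-yl]pyrrolidine-1-carboxylate F5. Desilylation at oxygen (Bu4NF, AcOH, THF, 0 °C) gives tert-butyl (2S,5S)-2-{(3S,5R)-3,6-dihydroxy-5-methyl-1-[4-methyl-5-(trimethylsilyl)furan-3-yl]hexan-3-yl}-5-[(2S,4S)-4-methyl-5-oxooxolan-2-yl]pyrrolidine-1-carboxylate F6, and oxidative lactonisation (TEMPO, PhI(OAc)2, CH2Cl2) returns 25.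

**Step 3.** Insufficient anti (2,5-trans) selectivity at the iminium ion, or insufficient threo selectivity, would leave inseparable or low-yielding mixtures, because both centres are set in one intermolecular bond formation.

Fallback: the two centres are set one after the other by known reactions. It sets out from 5 and returns at 8. trans-Selective organocopper transfer (CH2=CHMgBr, CuBr·SMe2, BF3·OEt2, Et2O, −78 °C) gives 2-benzyl 1-tert-butyl (2S,5S)-5-ethenylpyrrolidine-1,2-dicarboxylate F7. Ozonolysis (O3, CH2Cl2, −78 °C; Me2S) gives 2-benzyl 1-tert-butyl (2S,5S)-5-formylpyrrolidine-1,2-dicarboxylate F8, and Pinnick oxidation (NaClO2, NaH2PO4, 2-methylbut-2-ene) gives (2S,5S)-5-[(benzyloxy)carbonyl]-1-(tert-butoxycarbonyl)pyrrolidine-2-carboxylic acid F9. Thioesterification as in step 5 gives 2-benzyl 1-tert-butyl (2S,5S)-5-[(ethylsulfanyl)carbonyl]pyrrolidine-1,2-dicarboxylate F10. Methyl (S)-3-hydroxy-2-methylpropanoate, a catalogue compound, is iodinated as in step 6 to methyl (R)-3-iodo-2-methylpropanoate F11 (the enantiomer of 11), which gives [(2R)-3-methoxy-2-methyl-3-oxopropyl]zinc iodide F12; Fukuyama coupling of F12 with F10 as in step 7 gives 2-benzyl 1-tert-butyl (2S,5S)-5-[(3S)-4-methoxy-3-methyl-4-oxobutanoyl]pyrrolidine-1,2-dicarboxylate F13. Felkin–Anh reduction with LiBH(s-Bu)3 (THF, −78 °C) and lactonisation of the alkoxide give 2-benzyl 1-tert-butyl (2S,5S)-5-[(2S,4S)-4-methyl-5-oxooxolan-2-yl]pyrrolidine-1,2-dicarboxylate F14, and hydrogenolysis (H2, Pd/C) returns 8.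

**Step 14.** The liberated secondary amine may undergo O-to-N acyl transfer with lactone ring E or ring C (six-membered lactam formation) before it condenses with the masked aldehyde, and the aminal centre may equilibrate slowly or incompletely.

Fallback: the hemiacetal is turned into a leaving group so that N–C bond formation is a fast substitution through the acyloxycarbenium ion and not a condensation. It sets out from 28 and returns at 30. Acetylation (Ac2O, pyridine, DMAP cat.) gives tert-butyl (2S,5S)-2-{(2S,4R)-2-[2-(2-acetoxy-4-methyl-5-oxo-2,5-dihydrofuran-3-yl)ethyl]-4-methyl-5-oxooxolan-2-yl}-5-[(2S,4S)-4-methyl-5-oxooxolan-2-yl]pyrrolidine-1-carboxylate F15. CF3CO2H in CH2Cl2 at 0 °C then removes Boc while the amine stays protonated, and addition of Et3N at −20 °C releases the amine, which displaces acetate to give 30.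

**Step 11.** Loss of HCl from the chloroethyl chain by the alkyllithium, or protonation of the hindered furyllithium 20 before methylation, would lower the yield.

Fallback: the methyl group is introduced by cross-coupling instead of lithiation. It sets out from 19 and returns at 21: Negishi coupling with MeZnCl and PdCl2(dppf) in THF at 60 °C, which leaves the primary alkyl chloride and the C–Si bond alone. No compound outside the compound list is made (F0).

## Further compounds

F1 | step 12 | {2-[4-methyl-5-(trimethylsilyl)furan-3-yl]ethyl}zinc chloride | Cl[Zn]CCc1coc([Si](C)(C)C)c1C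
F2 | step 12 | tert-butyl (2S,5S)-2-{3-[4-methyl-5-(trimethylsilyl)furan-3-yl]propanoyl}-5-[(2S,4S)-4-methyl-5-oxooxolan-2-yl]pyrrolidine-1-carboxylate | Cc1c(CCC(=O)[C@@H]2CC[C@@H]([C@@H]3C[C@H](C)C(=O)O3)N2C(=O)OC(C)(C)C)coc1[Si](C)(C)C
F3 | step 12 | (2S)-3-iodo-2-methylpropan-1-ol | OC[C@H](C)CI
F4 | step 12 | tert-butyl{[(2S)-3-iodo-2-methylpropyl]oxy}dimethylsilane | CC(C)(C)[Si](C)(C)OC[C@H](C)CI
F5 | step 12 | tert-butyl (2S,5S)-2-{(3S,5R)-6-[(tert-butyldimethylsilyl)oxy]-3-hydroxy-5-methyl-1-[4-methyl-5-(trimethylsilyl)furan-3-yl]hexan-3-yl}-5-[(2S,4S)-4-methyl-5-oxooxolan-2-yl]pyrrolidine-1-carboxylate | CC(C)(C)[Si](C)(C)OC[C@H](C)C[C@@](O)(CCc1coc([Si](C)(C)C)c1C)[C@@H]1CC[C@@H]([C@@H]2C[C@H](C)C(=O)O2)N1C(=O)OC(C)(C)C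
F6 | step 12 | tert-butyl (2S,5S)-2-{(3S,5R)-3,6-dihydroxy-5-methyl-1-[4-methyl-5-(trimethylsilyl)furan-3-yl]hexan-3-yl}-5-[(2S,4S)-4-methyl-5-oxooxolan-2-yl]pyrrolidine-1-carboxylate | OC[C@H](C)C[C@@](O)(CCc1coc([Si](C)(C)C)c1C)[C@@H]1CC[C@@H]([C@@H]2C[C@H](C)C(=O)O2)N1C(=O)OC(C)(C)C
F7 | step 3 | 2-benzyl 1-tert-butyl (2S,5S)-5-ethenylpyrrolidine-1,2-dicarboxylate | O=C(OCc1ccccc1)[C@@H]1CC[C@@H](C=C)N1C(=O)OC(C)(C)C
F8 | step 3 | 2-benzyl 1-tert-butyl (2S,5S)-5-formylpyrrolidine-1,2-dicarboxylate | O=C(OCc1ccccc1)[C@@H]1CC[C@@H](C=O)N1C(=O)OC(C)(C)C
F9 | step 3 | (2S,5S)-5-[(benzyloxy)carbonyl]-1-(tert-butoxycarbonyl)pyrrolidine-2-carboxylic acid | O=C(OCc1ccccc1)[C@@H]1CC[C@@H](C(=O)O)N1C(=O)OC(C)(C)C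
F10 | step 3 | 2-benzyl 1-tert-butyl (2S,5S)-5-[(ethylsulfanyl)carbonyl]pyrrolidine-1,2-dicarboxylate | O=C(OCc1ccccc1)[C@@H]1CC[C@@H](C(=O)SCC)N1C(=O)OC(C)(C)C
F11 | step 3 | methyl (R)-3-iodo-2-methylpropanoate | COC(=O)[C@@H](C)CI
F12 | step 3 | [(2R)-3-methoxy-2-methyl-3-oxopropyl]zinc iodide | COC(=O)[C@@H](C)C[Zn]I
F13 | step 3 | 2-benzyl 1-tert-butyl (2S,5S)-5-[(3S)-4-methoxy-3-methyl-4-oxobutanoyl]pyrrolidine-1,2-dicarboxylate | O=C(OCc1ccccc1)[C@@H]1CC[C@@H](C(=O)C[C@H](C)C(=O)OC)N1C(=O)OC(C)(C)C
F14 | step 3 | 2-benzyl 1-tert-butyl (2S,5S)-5-[(2S,4S)-4-methyl-5-oxooxolan-2-yl]pyrrolidine-1,2-dicarboxylate | O=C(OCc1ccccc1)[C@@H]1CC[C@@H]([C@@H]2C[C@H](C)C(=O)O2)N1C(=O)OC(C)(C)C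
F15 | step 14 | tert-butyl (2S,5S)-2-{(2S,4R)-2-[2-(2-acetoxy-4-methyl-5-oxo-2,5-dihydrofuran-3-yl)ethyl]-4-methyl-5-oxooxolan-2-yl}-5-[(2S,4S)-4-methyl-5-oxooxolan-2-yl]pyrrolidine-1-carboxylate | CC(=O)OC1OC(=O)C(C)=C1CC[C@]1(C[C@@H](C)C(=O)O1)[C@@H]1CC[C@@H]([C@@H]2C[C@H](C)C(=O)O2)N1C(=O)OC(C)(C)C
F0 | step 11 | none | none
A1 | alternative 1 | azido ketone: prop-2-enyl (2Z)-2-(2-oxocyclohexylidene)propanoate with spiro lactone ring C on the ring and a 3-azido-3-[(2S,4S)-4-methyl-5-oxooxolan-2-yl]propyl chain on the ketone α-carbon | C=CCOC(=O)/C(C)=C1/CC[C@]2(C[C@@H](C)C(=O)O2)[C@H](CC[C@H](N=[N+]=[N-])[C@@H]2C[C@H](C)C(=O)O2)C1=O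
A2 | alternative 1 | tricyclic unsaturated lactam (maleamate allyl ester) with rings A, B, C and E | C=CCOC(=O)/C(C)=C1/CC[C@]2(C[C@@H](C)C(=O)O2)[C@@H]2CC[C@@H]([C@@H]3C[C@H](C)C(=O)O3)N2C1=O
A3 | alternative 2 | divinyl aminal: N-(4-ethenyl-3-methyl-5-oxo-2,5-dihydrofuran-2-yl)pyrrolidine with a 2-ethenyl lactone ring C and lactone ring E | C=C[C@]1(C[C@@H](C)C(=O)O1)[C@@H]1CC[C@@H]([C@@H]2C[C@H](C)C(=O)O2)N1[C@H]1OC(=O)C(C)=C1C=C
A4 | alternative 2 | didehydro target with a ring B alkene conjugated to butenolide ring D | CC1=C2C=C[C@]3(C[C@@H](C)C(=O)O3)[C@@H]3CC[C@@H]([C@@H]4C[C@H](C)C(=O)O4)N3[C@H]2OC1=O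
A5 | alternative 3 | secondary N-benzylamine with (Z)-alkene, methyl ester chain, lactone ring C and the acetal / tert-butyl enoate unit | CC(C)(C)OC(=O)/C(C)=C(/CC[C@]1(C[C@@H](C)C(=O)O1)[C@H](CC/C=C\C[C@H](C)C(=O)OC)NCc1ccccc1)C(OC)OC
A6 | alternative 3 | N-benzyl pyrrolidine with spiro lactone ring C, lactone ring E and the masked hydroxybutenolide | CC(C)(C)OC(=O)/C(C)=C(/CC[C@]1(C[C@@H](C)C(=O)O1)[C@@H]1CC[C@@H]([C@@H]2C[C@H](C)C(=O)O2)N1Cc1ccccc1)C(OC)OC
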